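**Strategy**

Everything rests on opening the pyranone ring (ring C) at the aryl ether bond O1–C8a and at C2–C3. C8a lies on ring A ortho to the C4 ketone, and C2–C3 is the α,β-bond of that ketone, so ring C is read as an aldehyde C=O added across an α-methoxy ketone carbon and an SNAr-active C–F carbon. In one pot a tin(II)-catalysed asymmetric Mukaiyama aldol makes C2–C3 and sets both stereocentres (anti), and fluoride then makes the silyl ether displace the ortho fluorine, closing O1–C8a and releasing Me3SiF. The precursors are the (Z)-trimethylsilyl enol ether of a 2-fluoroaryl methoxymethyl ketone and the dibenzylated ring-B aldehyde.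

Key step: step 4

Remark: compounds 1, 2 and 7 are taken as catalogue chemicals; the sense of induction of the tin(II)–(S)-diamine catalyst (attack on the Si face of the aldehyde) is assigned by analogy with its thioester aldols, and the D-proline-derived (R)-diamine is used instead should it prove opposite.

**Route**

Step 1
Reactants: 1 5-fluoro-1,2,3-trimethoxybenzene; 2 N,2-dimethoxy-N-methylacetamide
Product: 4 1-(6-fluoro-2,3,4-trimethoxyphenyl)-2-methoxyethan-1-one, via aryllithium 3 (not isolated)
Conditions: n-BuLi, THF, −78 °C; then 2, −78 °C; 1 M HCl, −78 → 0 °C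
Reagents that add atoms: none
Why: Directed ortho-lithiation removes one of the two equivalent ring protons, each flanked by F and OMe, and the aryllithium acylates the Weinreb amide, whose chelated tetrahedral adduct survives until the cold acidic quench so that no tertiary alcohol forms (Weinreb ketone synthesis); at −78 °C the ortho-fluoroaryllithium should not lose LiF.

Step 2
Reactants: 4 1-(6-fluoro-2,3,4-trimethoxyphenyl)-2-methoxyethan-1-one
Product: 6 trimethyl{[(Z)-1-(6-fluoro-2,3,4-trimethoxyphenyl)-2-methoxyethenyl]oxy}silane, via lithium enolate 5 (not isolated)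
Conditions: LiHMDS, THF, −78 °C; TMSCl, −78 → 0 °C; non-aqueous work-up (pentane, filtration)
Reagents that add atoms: chlorotrimethylsilane, C[Si](C)(C)Cl
Why: Kinetic deprotonation of the only enolisable position gives the lithium enolate with OMe and OLi cis through five-membered chelation, and O-silylation fixes it as the (Z)-silyl enol ether (enol silane formation); no stereocentre is formed.

Step 3
Reactants: 7 3,5-dihydroxy-4-methoxybenzaldehyde
Product: 8 3,5-bis(benzyloxy)-4-methoxybenzaldehyde
Conditions: BnBr, K2CO3, DMF, 50 °C
Reagents that add atoms: benzyl bromide, BrCc1ccccc1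
Why: Williamson ether synthesis on both phenols gives benzyl ethers that should survive Lewis acid catalysis and fluoride and that leave later by neutral hydrogenolysis.

Step 4
Reactants: 6 trimethyl{[(Z)-1-(6-fluoro-2,3,4-trimethoxyphenyl)-2-methoxyethenyl]oxy}silane; 8 3,5-bis(benzyloxy)-4-methoxybenzaldehyde
Product: 10 (2R,3R)-2-[3,5-bis(benzyloxy)-4-methoxyphenyl]-3,5,6,7-tetramethoxy-2,3-dihydro-4H-chromen-4-one, via aldol silyl ether 9 (not isolated)
Conditions: Sn(OTf)2 (20 mol %), (S)-1-ethyl-2-(piperidin-1-ylmethyl)pyrrolidine (24 mol %), EtCN, −78 °C, slow addition of 6 and 8; then CsF, DMF, −40 → 0 °C; pH 7 buffer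
Reagents that add atoms: none
Why: The tin(II) triflate–(S)-diamine Lewis acid binds aldehyde 8, and the (Z)-enol silane 6 adds to its Si face through an open transition state in which the α-methoxy oxygen also coordinates tin, which forms C2–C3 as the anti adduct and passes Me3Si to the new oxygen (catalytic asymmetric Mukaiyama aldol; closest precedent: tin(II)–diamine aldols of α-alkoxy silyl enolates with aromatic aldehydes to anti-1,2-diol derivatives). Fluoride then cleaves the O–Si bond of 9, and the alkoxide adds to C8a, the fluorine-bearing carbon of ring A ortho to the C4 ketone, and expels fluoride (intramolecular SNAr by addition–elimination through the Meisenheimer enolate; fluoride-promoted aryl ether formation from silyl ethers and activated aryl fluorides is the known type). The pyranone ring closes in a 6-endo-trig sense onto the C8a=C4a–C4=O acceptor. C2 (R) is set by the catalyst-controlled face of the aldehyde and is carried unchanged into the ring because its C–O bond is never broken; C3 (R) is set by the anti selectivity of the aldol and is expected to be backed by thermodynamics, since the 2,3-trans diequatorial chromanone should be the more stable epimer at the only enolisable centre. The step needs ring closure to outrun retro-aldol of the free alkoxide and needs the achiral silyl triflate pathway to stay slow: the first should be secured by ortho-carbonyl activation of the C–F bond, the low temperature and the strong Si–F bond that regenerates fluoride, the second by slow addition of both partners in propionitrile.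

Step 5
Reactants: 10 (2R,3R)-2-[3,5-bis(benzyloxy)-4-methoxyphenyl]-3,5,6,7-tetramethoxy-2,3-dihydro-4H-chromen-4-one
Product: 11 (2R,3R)-2-(3,5-dihydroxy-4-methoxyphenyl)-3,5,6,7-tetramethoxy-2,3-dihydro-4H-chromen-4-one
Conditions: H2 (1 atm), 10% Pd/C, EtOAc–MeOH, rt
Reagents that add atoms: none
Why: Hydrogenolysis of the two benzyl aryl ethers over Pd/C should be much faster than cleavage of the ring C2–O1 bond or reduction of the hindered aryl ketone, and the neutral medium leaves C2 and the enolisable C3 untouched.

**Compound list**

1 | 5-fluoro-1,2,3-trimethoxybenzene | COc1cc(F)cc(OC)c1OC | starting material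
2 | N,2-dimethoxy-N-methylacetamide | COCC(=O)N(C)OC | starting material
3 | (6-fluoro-2,3,4-trimethoxyphenyl)lithium (not isolated) | [Li]c1c(F)cc(OC)c(OC)c1OC | intermediate
4 | 1-(6-fluoro-2,3,4-trimethoxyphenyl)-2-methoxyethan-1-one | COCC(=O)c1c(F)cc(OC)c(OC)c1OC | intermediate
5 | lithium (Z)-1-(6-fluoro-2,3,4-trimethoxyphenyl)-2-methoxyethen-1-olate (not isolated) | [Li]O/C(=C\OC)c1c(F)cc(OC)c(OC)c1OC | intermediate
6 | trimethyl{[(Z)-1-(6-fluoro-2,3,4-trimethoxyphenyl)-2-methoxyethenyl]oxy}silane | CO/C=C(\O[Si](C)(C)C)c1c(F)cc(OC)c(OC)c1OC | intermediate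
7 | 3,5-dihydroxy-4-methoxybenzaldehyde | COc1c(O)cc(C=O)cc1O | starting material
8 | 3,5-bis(benzyloxy)-4-methoxybenzaldehyde | COc1c(OCc2ccccc2)cc(C=O)cc1OCc1ccccc1 | intermediate
9 | (2R,3R)-3-[3,5-bis(benzyloxy)-4-methoxyphenyl]-1-(6-fluoro-2,3,4-trimethoxyphenyl)-2-methoxy-3-[(trimethylsilyl)oxy]propan-1-one (anti, not isolated) | COc1cc(F)c(c(OC)c1OC)C(=O)[C@H](OC)[C@@H](c1cc(OCc2ccccc2)c(OC)c(OCc2ccccc2)c1)O[Si](C)(C)C | intermediate
10 | (2R,3R)-2-[3,5-bis(benzyloxy)-4-methoxyphenyl]-3,5,6,7-tetramethoxy-2,3-dihydro-4H-chromen-4-one (2,3-trans) | COc1cc2c(c(OC)c1OC)C(=O)[C@H](OC)[C@@H](c1cc(OCc3ccccc3)c(OC)c(OCc3ccccc3)c1)O2 | intermediate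
11 | (2R,3R)-2-(3,5-dihydroxy-4-methoxyphenyl)-3,5,6,7-tetramethoxy-2,3-dihydro-4H-chromen-4-one (2,3-trans) | COc1cc2c(c(OC)c1OC)C(=O)[C@H](OC)[C@@H](c1cc(O)c(OC)c(O)c1)O2 | target

**Count and risks**

Total steps: 5. Longest linear sequence: 4 (steps 1, 2, 4, 5).

Steps most likely to fail:

1. Step 4. Retro-aldol of the fluoride-liberated alkoxide, or reversible opening of the new pyranone through its C3 enolate, may compete with ring closure and erode the configuration at C2; facial control by the tin(II) catalyst may also be incomplete with a ketone-derived enol silane. The fallback sets out from ketone 4 and aldehyde 8 and comes back at 10. Ketone 4 is deprotonated with LiHMDS in THF at −78 °C (lithium enolate 5) and 8 is added. The resulting lithium 3-[3,5-bis(benzyloxy)-4-methoxyphenyl]-1-(6-fluoro-2,3,4-trimethoxyphenyl)-2-methoxy-3-oxidopropan-1-one (racemic, both diastereomers) F1 is driven to ring closure with DMPU at −20 → 20 °C. Here aldol and retro-aldol may equilibrate freely and only the SNAr is irreversible, so the sequence should funnel to the racemic 2,3-trans chromanone. This is 10 together with (2S,3S)-2-[3,5-bis(benzyloxy)-4-methoxyphenyl]-3,5,6,7-tetramethoxy-2,3-dihydro-4H-chromen-4-one F2, which is removed by preparative SFC on a chiral stationary phase (amylose tris(3,5-dimethylphenylcarbamate)).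

2. Step 1. Elimination of LiF from the ortho-fluoroaryllithium to an aryne, or proton transfer from the amide to the organolithium, may consume 3 before acylation. The fallback sets out from 1 and comes back at 4. It replaces metalation by electrophilic substitution: Friedel–Crafts acylation of 1 with methoxyacetyl chloride and SnCl4 in CH2Cl2 at −20 → 0 °C. The two free ring positions are equivalent and activated by ortho and para methoxy groups, so 4 should form directly and no new compound arises (F0).

3. Step 5. Over-reduction may accompany debenzylation, by hydrogenolysis of the benzylic C2–O1 bond or reduction of the C4 ketone. The fallback sets out from 7 and comes back at 11, and changes the protecting group so that no reducing agent is needed. Aldehyde 7 is protected with MOMCl and i-Pr2NEt in CH2Cl2 as 4-methoxy-3,5-bis(methoxymethoxy)benzaldehyde F3. This is taken through the annulation of step 4 with 6, via (2R,3R)-1-(6-fluoro-2,3,4-trimethoxyphenyl)-2-methoxy-3-[4-methoxy-3,5-bis(methoxymethoxy)phenyl]-3-[(trimethylsilyl)oxy]propan-1-one F4 (not isolated), to (2R,3R)-3,5,6,7-tetramethoxy-2-[4-methoxy-3,5-bis(methoxymethoxy)phenyl]-2,3-dihydro-4H-chromen-4-one F5. HCl in MeOH at 40 °C should then free both phenols to give 11; the acid can at most move C3 towards the trans epimer.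

Further compounds
F1 | step 4 | lithium 3-[3,5-bis(benzyloxy)-4-methoxyphenyl]-1-(6-fluoro-2,3,4-trimethoxyphenyl)-2-methoxy-3-oxidopropan-1-one (racemic, both diastereomers) | COc1cc(F)c(c(OC)c1OC)C(=O)C(OC)C(O[Li])c1cc(OCc2ccccc2)c(OC)c(OCc2ccccc2)c1
F2 | step 4 | (2S,3S)-2-[3,5-bis(benzyloxy)-4-methoxyphenyl]-3,5,6,7-tetramethoxy-2,3-dihydro-4H-chromen-4-one | COc1cc2c(c(OC)c1OC)C(=O)[C@@H](OC)[C@H](c1cc(OCc3ccccc3)c(OC)c(OCc3ccccc3)c1)O2
F0 | step 1 | none | none
F3 | step 5 | 4-methoxy-3,5-bis(methoxymethoxy)benzaldehyde | COCOc1cc(C=O)cc(OCOC)c1OC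
F4 | step 5 | (2R,3R)-1-(6-fluoro-2,3,4-trimethoxyphenyl)-2-methoxy-3-[4-methoxy-3,5-bis(methoxymethoxy)phenyl]-3-[(trimethylsilyl)oxy]propan-1-one | COc1cc(F)c(c(OC)c1OC)C(=O)[C@H](OC)[C@@H](c1cc(OCOC)c(OC)c(OCOC)c1)O[Si](C)(C)C
F5 | step 5 | (2R,3R)-3,5,6,7-tetramethoxy-2-[4-methoxy-3,5-bis(methoxymethoxy)phenyl]-2,3-dihydro-4H-chromen-4-one | COc1cc2c(c(OC)c1OC)C(=O)[C@H](OC)[C@@H](c1cc(OCOC)c(OC)c(OCOC)c1)O2
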